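Early times already say much: the eta flask, which is the flask asked about, has been followed to 120 s, and a beta flask with twice the free catalyst has been followed to 4.00 min.

all flasks: substrate 0.10 M

| run | reagent | free catalyst | remark | time |
|---|---|---|---|---|
| eta | 0.10 M | 15 mM | the very flask that is asked about, followed so far |  |
| beta | 0.10 M | 30 mM | run made earlier |  |
| flask | 0.100 M | 15 mM |  | 6.0 min |

eta run (percent of the substrate charged)

| time / s | substrate / % | product / % | catalyst intermediate A / % |
|---|---|---|---|
| 25.0 | 90.7 | 1.3 | 4.9 |
| 50.0 | 83.2 | 8.8 | 5.4 |
| 80.0 | 77.3 | 14.4 | 5.6 |
| 120 | 68.5 | 23.0 | 4.6 |

beta run (percent of the substrate charged)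

| time / min | substrate / % | product / % | catalyst intermediate A / % |
|---|---|---|---|
| 1.00 | 64.9 | 17.3 | 9.9 |
| 2.00 | 46.1 | 41.6 | 8.2 |
| 3.00 | 30.0 | 56.4 | 8.4 |
| 4.00 | 19.0 | 66.9 | 11.3 |

(readings scatter by 1 percentage point)

- why nothing more happens at 6.0 min, or that something still does (all of the substrate has reacted / the reagent has run out first / no working catalyst is left / it is still moving)
- conversion of substrate at 6.0 min
- amount of product at 6.0 min, in percent of the substrate charged
- amount of catalyst intermediate A at 6.0 min, in percent of the substrate charged
- amount of product if the flask were left three thousand times as long, in percent of the substrate charged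

- the reaction counts as stopped when no species that holds the substrate changes by six tenths of a point or more over the second half of the time

After an opening drop of substrate, ln S, the logarithm of the substrate share, falls steadily: by 0.167 /min in the eta flask and 0.409 /min in the beta flask, both as readings. Dividing one rate by the other removes time and gives 0.408, against a catalyst ratio of 0.500. The eta span is short and its readings scatter, so I carry the catalyst ratio forward as an assumption, not as a finding. For the asked 6.0 min this gives τ = 3.00 min: the beta-equivalent time, a flask's time multiplied by its catalyst over the catalyst of the beta flask, with substrate and reagent charged as in the beta flask, the usual normalised time scale.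

Does anything stop by then? Beyond that point the beta flask still loses 11 percentage points of substrate by 4.00 min, so I expect the eta flask to be still moving.

How far has it gone? At 3.00 min the beta flask reads substrate 30.0%, which gives a conversion of 70.0%. In the eta flask at 120 s, substrate and product fall short of the charge by 8.50%; holding that shortfall, my reckoning for the asked time leaves product 61.5%.

The forecast says it is still moving, with conversion 66% (59% to 72%), product 57.5% (50% to 64%), catalyst intermediate A 5% (3.5% to 6.5%) and eventual product 96% (80% to 100%): “Extrapolating eta gives S of about 34% at 360 s, so the flask is still moving.” My conversion stands 4 points above it.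

For the eta flask the outcome is: it is still moving, with conversion 67.3%, product 59.8%, catalyst intermediate A 5.46% and eventual product >99.9%.

    catalyst intermediate B → catalyst intermediate C (k = 3.78 /min)
    reagent + catalyst intermediate A → catalyst intermediate B (k = 31.5 /M/min)
    catalyst intermediate C → free catalyst + product (k = 31.3 /min)
    substrate + free catalyst → catalyst intermediate A (k = 26.9 /M/min)

A neighbour flask with 0.025 M of free catalyst has τ = 5.00 min at the same 6.0 min; running the beta slope on from its last reading gives substrate 12.6%, and at that time the neighbour flask holds 12.6%. The eta flask has not come to rest at 6.0 min: over the second half of the time a share moved by 26 points. Ten times the time in the eta flask means τ = 30.0 min, and there the conversion reaches 100%. Product gains a further 40 points to reach 99.3%, while catalyst intermediate A falls to 0.688%.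

All runs are calculated with made-up constants.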